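**Plan**
1. Lettering: rings A to H run from the 2,4,6-trihydroxyphenoxy end to the 3,4,5-trihydroxyphenoxy end. In rings B to H, position 1 is the carbon whose oxygen leads back toward ring A.
2. Enabling feature: ring D is a hydroquinone unit. Its two para oxygens are bound to position 6 of ring C and position 1 of ring E. Each of these carbons lies para to a hydroxyl-bearing carbon (position 3 of ring C, position 4 of ring E). That carbon can travel as a formyl group, which activates a fluoride and is later oxidised out to the hydroxyl.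
3. Cuts: first the two O(ring D)–aryl bonds, giving an ABC fluoroaldehyde, 2,6-dimethoxyhydroquinone and an EFGH fluoroaldehyde. Then the ring F–ring G, E–F and G–H ethers in one half and the B–C and A–B ethers in the other, each at a carbon ortho or para to a formyl group.
4. Forward order: A + B, then C. Separately H + G and F + E, then EF + GH. Finally ABC + D + EFGH in one flask. No ring is formed; all eight come from benzene building blocks.
5. Between displacements the spent formyl group becomes a hydroxyl (Baeyer–Villiger). That hydroxyl directs a new one-carbon unit to its ortho carbon, para to the next fluoride. All hydroxyls travel as methyl ethers, removed last with BBr3.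
6. Stereochemistry: none to set. The target has no stereocentre and its diaryl ether bonds rotate freely.

Key step: step 22

Assumption: the six aromatic starting materials (1, 4, 7, 14, 18, 24) are taken as catalogue compounds. A one-pot oxidation and methanolysis is counted as one step.

**ABC fluoroaldehyde**

Step 1
Reactants: 1 2,4,6-trimethoxybenzaldehyde
Product: 3 2,4,6-trimethoxyphenol, via 2,4,6-trimethoxyphenyl formate 2 (not isolated)
Conditions: mCPBA, CH2Cl2, 0 °C to rt; NaHCO3 wash, solvent swap; cat. K2CO3, MeOH, Ar, rt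
Reagents that add atoms: mCPBA, OOC(=O)c1cccc(Cl)c1
Why: Baeyer–Villiger oxidation: the three methoxy donors make aryl migration in the Criegee adduct much faster than hydride migration, and methanol then transesterifies the formate.

Step 2
Reactants: 3 2,4,6-trimethoxyphenol; 4 4-fluoro-2,6-dimethoxybenzaldehyde
Product: 5 AB aldehyde (2,6-dimethoxy-4-(2,4,6-trimethoxyphenoxy)benzaldehyde)
Conditions: K2CO3, DMF, N2, 100 °C
Reagents that add atoms: none
Why: Nucleophilic aromatic substitution by addition–elimination: the para formyl group carries the charge of the Meisenheimer anion, and the fluorine-bearing carbon of 4 has only hydrogen neighbours, so even the doubly flanked phenoxide of 3 can reach it.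

Step 3
Reactants: 5 AB aldehyde
Product: 6 AB salicylaldehyde (2-hydroxy-6-methoxy-4-(2,4,6-trimethoxyphenoxy)benzaldehyde)
Conditions: BCl3 (1.1 equiv), CH2Cl2, −78 to 0 °C; H2O
Reagents that add atoms: none
Why: Chelation-controlled ether cleavage: BCl3 binds the formyl oxygen and one ortho methoxy oxygen in a six-membered chelate and chloride removes only that methyl group, the two ortho methoxyls being equivalent and the boron chelate of the product resisting a second cleavage.

Step 4
Reactants: 6 AB salicylaldehyde; 7 3,4-difluoro-2-methoxybenzaldehyde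
Product: 8 ABC dialdehyde (formyl at position 4 of ring B and position 4 of ring C; fluorine at position 6 of ring C)
Conditions: Cs2CO3, DMSO, N2, 90 °C
Reagents that add atoms: none
Why: Nucleophilic aromatic substitution: in 7 only the fluorine para to the formyl group is activated, while the neighbouring fluorine (meta to formyl) speeds the attack by induction and stays as the future leaving group at position 6 of ring C.

Step 5
Reactants: 8 ABC dialdehyde
Product: 10 ABC bisphenol (hydroxyl in place of both formyl groups of 8), via ABC bis-formate 9 (not isolated)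
Conditions: mCPBA (2.5 equiv), CH2Cl2, 0 °C to rt; NaHCO3 wash, solvent swap; cat. K2CO3, MeOH, Ar, rt
Reagents that add atoms: mCPBA, OOC(=O)c1cccc(Cl)c1
Why: Double Baeyer–Villiger oxidation: each formyl group sits on a ring with ortho and para oxygen donors, so both aryl groups migrate, and methanolysis frees the hydroxyls at position 4 of ring B and position 4 of ring C.

Step 6
Reactants: 10 ABC bisphenol
Product: 11 ABC hydroxymethyl bisphenol (CH2OH at position 3 of ring C)
Conditions: 37% aq. HCHO (excess), NaOH, H2O–THF, Ar, 40 °C; AcOH to pH 6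
Reagents that add atoms: formaldehyde, C=O
Why: Lederer–Manasse hydroxymethylation: in base only phenoxide rings attack formaldehyde, the ring C phenoxide has a single open ortho or para carbon (position 3) and the ring B phenoxide has none, and this route is preferred to magnesium-mediated formylation because a 2-methoxyphenol holds magnesium as a chelate on the wrong side of the oxygen.

Step 7
Reactants: 11 ABC hydroxymethyl bisphenol
Product: 12 ABC benzylic alcohol (both phenols methylated)
Conditions: MeI, K2CO3, DMF, rt
Reagents that add atoms: iodomethane, CI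
Why: Williamson ether synthesis: K2CO3 ionises only the two phenols, so the benzylic alcohol stays free.

Step 8
Reactants: 12 ABC benzylic alcohol
Product: 13 ABC fluoroaldehyde (5-[2,3-dimethoxy-5-(2,4,6-trimethoxyphenoxy)phenoxy]-4-fluoro-2,3-dimethoxybenzaldehyde)
Conditions: activated MnO2, CH2Cl2, rt
Reagents that add atoms: none
Why: MnO2 oxidation of an electron-rich benzylic alcohol, which stops at the aldehyde and places formyl para to the fluorine of ring C.

**Building block for rings E and G**

Step 9
Reactants: 14 3,4-difluoroanisole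
Product: 15 (2,3-difluoro-6-methoxyphenyl)trimethylsilane
Conditions: LiN(iPr)2 (LDA), THF, −78 °C; Me3SiCl, −78 °C to rt
Reagents that add atoms: chlorotrimethylsilane, C[Si](C)(C)Cl
Why: Directed ortho-metalation: the proton between methoxy and fluorine is the most acidic one in 14, and silylation blocks this site for the next step.

Step 10
Reactants: 15 (2,3-difluoro-6-methoxyphenyl)trimethylsilane
Product: 16 2,3-difluoro-5-methoxy-4-(trimethylsilyl)benzaldehyde
Conditions: lithium 2,2,6,6-tetramethylpiperidide (LiTMP), THF, −78 °C; DMF; H2O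
Reagents that add atoms: N,N-dimethylformamide, CN(C)C=O
Why: Second ortho-metalation with DMF quench: with the best site blocked, the hindered amide base follows acidity and removes the only remaining proton next to a fluorine and not the one next to methoxy.

Step 11
Reactants: 16 2,3-difluoro-5-methoxy-4-(trimethylsilyl)benzaldehyde
Product: 17 2,3-difluoro-5-methoxybenzaldehyde
Conditions: CsF (0.2 equiv), DMF–H2O (20:1), rt
Reagents that add atoms: none
Why: Fluoride-catalysed protodesilylation: the aryl anion leaving the pentacoordinate silicate is stabilised by the ortho fluorine, the ortho methoxy group and the para formyl group, and water protonates it.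

**GH fluoroaldehyde**

Step 12
Reactants: 17 2,3-difluoro-5-methoxybenzaldehyde; 18 3,4,5-trimethoxyphenol
Product: 19 GH aldehyde (3-fluoro-5-methoxy-2-(3,4,5-trimethoxyphenoxy)benzaldehyde)
Conditions: K2CO3, DMF, N2, 100 °C
Reagents that add atoms: none
Why: Nucleophilic aromatic substitution ortho to a formyl group: only the fluorine at position 2 of 17 is conjugated with the aldehyde, and the adjacent fluorine activates it further and survives as the later leaving group at position 1 of ring G.

Step 13
Reactants: 19 GH aldehyde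
Product: 21 GH phenol (3-fluoro-5-methoxy-2-(3,4,5-trimethoxyphenoxy)phenol), via GH formate 20 (not isolated)
Conditions: mCPBA, CH2Cl2, rt to 40 °C; NaHCO3 wash, solvent swap; cat. K2CO3, MeOH, rt
Reagents that add atoms: mCPBA, OOC(=O)c1cccc(Cl)c1
Why: Baeyer–Villiger oxidation of a 2-aryloxybenzaldehyde, in which the ortho aryloxy donor favours aryl migration, followed by methanolysis of the formate.

Step 14
Reactants: 21 GH phenol
Product: 22 GH salicylaldehyde (4-fluoro-2-hydroxy-6-methoxy-3-(3,4,5-trimethoxyphenoxy)benzaldehyde)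
Conditions: MgCl2, Et3N, (CH2O)n, THF, reflux; 1 M HCl
Reagents that add atoms: paraformaldehyde (as formaldehyde), C=O
Why: Casnati–Skattebøl ortho-formylation: the magnesium phenoxide passes bound formaldehyde to its ortho carbon and a second formaldehyde oxidises the benzylic alkoxide, position 4 of ring G being the only free ortho site and activated by the adjacent methoxy group, while the diaryl ether oxygen on the other side is too weak a ligand to hold magnesium away.

Step 15
Reactants: 22 GH salicylaldehyde
Product: 23 GH fluoroaldehyde (4-fluoro-2,6-dimethoxy-3-(3,4,5-trimethoxyphenoxy)benzaldehyde)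
Conditions: MeI, K2CO3, DMF, rt
Reagents that add atoms: iodomethane, CI
Why: Williamson ether synthesis at room temperature, where methylation of the phenoxide is far faster than any attack on the fluoride that now lies para to formyl.

**EFGH fluoroaldehyde**

Step 16
Reactants: 24 2,6-dimethoxy-1,4-benzoquinone
Product: 25 2,6-dimethoxyhydroquinone
Conditions: Na2S2O4, H2O–EtOAc, rt, N2
Reagents that add atoms: none
Why: Two-electron reduction of a quinone by dithionite, a standard and fast reaction.

Step 17
Reactants: 25 2,6-dimethoxyhydroquinone; 17 2,3-difluoro-5-methoxybenzaldehyde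
Product: 26 EF phenol (3-fluoro-2-(4-hydroxy-3,5-dimethoxyphenoxy)-5-methoxybenzaldehyde)
Conditions: 25 (3 equiv), Cs2CO3 (1.2 equiv), degassed DMSO, Ar, 70 °C
Reagents that add atoms: none
Why: Nucleophilic aromatic substitution ortho to formyl with site choice: excess 25 and less than one equivalent of base per diol keep it as the monoanion of the more acidic open hydroxyl, and attack through the flanked oxygen would need an ether with four ortho substituents.

Step 18
Reactants: 26 EF phenol; 23 GH fluoroaldehyde
Product: 27 EFGH dialdehyde (formyl at position 5 of ring E and position 4 of ring G; fluorine at position 1 of ring E)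
Conditions: Cs2CO3, DMSO, 4 Å MS, Ar, 110 °C
Reagents that add atoms: none
Why: Nucleophilic aromatic substitution para to formyl: the flanked phenoxide of 26 attacks the fluorine-bearing carbon of 23, which has one hydrogen neighbour, while the fluorine of 26 is meta to its own formyl group and inert.

Step 19
Reactants: 27 EFGH dialdehyde
Product: 29 EFGH bisphenol (hydroxyl in place of both formyl groups of 27), via EFGH bis-formate 28 (not isolated)
Conditions: mCPBA (2.5 equiv), CH2Cl2, rt; NaHCO3 wash, solvent swap; cat. K2CO3, MeOH, Ar, rt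
Reagents that add atoms: mCPBA, OOC(=O)c1cccc(Cl)c1
Why: Double Baeyer–Villiger oxidation of the two kinds of aldehyde already oxidised in steps 5 and 13, followed by methanolysis to the hydroxyls at position 5 of ring E and position 4 of ring G.

Step 20
Reactants: 29 EFGH bisphenol
Product: 30 EFGH salicylaldehyde (formyl at position 4 of ring E)
Conditions: MgCl2, Et3N, (CH2O)n, THF, reflux; 1 M HCl
Reagents that add atoms: paraformaldehyde (as formaldehyde), C=O
Why: Casnati–Skattebøl ortho-formylation: of the two magnesium phenoxides only that of ring E has a free ortho carbon (position 4), the ring G phenoxide is flanked by two methoxyls, and aryl methyl ethers do not react.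

Step 21
Reactants: 30 EFGH salicylaldehyde
Product: 31 EFGH fluoroaldehyde (4-fluoro-2,6-dimethoxy-3-{3,5-dimethoxy-4-[3,4,5-trimethoxy-2-(3,4,5-trimethoxyphenoxy)phenoxy]phenoxy}benzaldehyde)
Conditions: MeI, K2CO3, DMF, rt
Reagents that add atoms: iodomethane, CI
Why: Williamson ether synthesis on both phenols, leaving formyl para to the fluorine at position 1 of ring E.

**Union and endgame**

Step 22
Reactants: 13 ABC fluoroaldehyde; 25 2,6-dimethoxyhydroquinone; 31 EFGH fluoroaldehyde
Product: 33 octamer dialdehyde (formyl at position 3 of ring C and position 4 of ring E; nineteen methyl ethers), via ABCD phenol 32 (not isolated)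
Conditions: 13 (1 equiv), 25 (1 equiv), Cs2CO3 (1.05 equiv), degassed DMSO, 4 Å MS, Ar, 80 °C; then 31 (1 equiv), Cs2CO3 (1.5 equiv), 115 °C
Reagents that add atoms: none
Why: Each bond forms by addition–elimination: the phenoxide adds to the fluorine-bearing carbon, the para formyl group takes up the charge of the Meisenheimer anion, and fluoride leaves. The closest known reaction is the displacement of fluoride from 4-fluorobenzaldehydes by phenoxides, doubled as in the condensation of hydroquinones with activated aryl fluorides to poly(aryl ether)s, and steps 17 and 18 rehearse the two halves on smaller partners. No ring is closed and no stereocentre is made. The selectivity needed is between the two hydroxyls of 25: with one equivalent of base the hydroxyl meta to both methoxyls is ionised first, and attack of the flanked oxygen on position 6 of ring C would give an ether with four ortho substituents, so only the open oxygen should react with 13 at 80 °C. The second charge of base then releases the flanked phenoxide of 32, which meets the fluoride of 31, a carbon with one hydrogen neighbour, at 115 °C. Fluoride is the only good leaving group para to either formyl group, the two fluorides are added one after the other in equimolar amounts, and air is excluded because the hydroquinone anion is easily oxidised.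

Step 23
Reactants: 33 octamer dialdehyde
Product: 35 octamer diol (hydroxyl at position 3 of ring C and position 4 of ring E), via octamer bis-formate 34 (not isolated)
Conditions: mCPBA (2.5 equiv), CH2Cl2, 0 °C to rt; NaHCO3 wash, solvent swap; cat. K2CO3, MeOH, Ar, rt
Reagents that add atoms: mCPBA, OOC(=O)c1cccc(Cl)c1
Why: Double Baeyer–Villiger oxidation: both formyl groups have an ortho methoxy and a para aryloxy donor, so the aryl groups migrate and the activating groups leave as formate, giving the hydroxyls the target has at these carbons.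

Step 24
Reactants: 35 octamer diol
Product: 36 CNP0175816.0 (target)
Conditions: BBr3 (about 3 equiv per OMe), CH2Cl2, Ar, −78 °C to rt; ice-water; Sephadex LH-20 under Ar
Reagents that add atoms: none
Why: Lewis-acid ether cleavage: BBr3 binds each methoxy oxygen and bromide attacks the methyl carbon by SN2, whereas the diaryl ether bonds offer no sp3 carbon and survive.

**Compound list**
1 | 2,4,6-trimethoxybenzaldehyde | COc1cc(OC)c(C=O)c(OC)c1 | starting material
2 | 2,4,6-trimethoxyphenyl formate | COc1cc(OC)c(OC=O)c(OC)c1 | intermediate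
3 | 2,4,6-trimethoxyphenol (ring A) | COc1cc(OC)c(O)c(OC)c1 | intermediate
4 | 4-fluoro-2,6-dimethoxybenzaldehyde (ring B) | COc1cc(F)cc(OC)c1C=O | starting material
5 | AB aldehyde, 2,6-dimethoxy-4-(2,4,6-trimethoxyphenoxy)benzaldehyde | COc1cc(OC)c(Oc2cc(OC)c(C=O)c(OC)c2)c(OC)c1 | intermediate
6 | AB salicylaldehyde, 2-hydroxy-6-methoxy-4-(2,4,6-trimethoxyphenoxy)benzaldehyde | COc1cc(OC)c(Oc2cc(O)c(C=O)c(OC)c2)c(OC)c1 | intermediate
7 | 3,4-difluoro-2-methoxybenzaldehyde (ring C) | COc1c(F)c(F)ccc1C=O | starting material
8 | ABC dialdehyde, 2-(2-fluoro-4-formyl-3-methoxyphenoxy)-6-methoxy-4-(2,4,6-trimethoxyphenoxy)benzaldehyde | COc1cc(OC)c(Oc2cc(OC)c(C=O)c(Oc3ccc(C=O)c(OC)c3F)c2)c(OC)c1 | intermediate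
9 | ABC bis-formate, the bis(formate ester) of 10 | COc1cc(OC)c(Oc2cc(OC)c(OC=O)c(Oc3ccc(OC=O)c(OC)c3F)c2)c(OC)c1 | intermediate
10 | ABC bisphenol, 2-(2-fluoro-4-hydroxy-3-methoxyphenoxy)-6-methoxy-4-(2,4,6-trimethoxyphenoxy)phenol | COc1cc(OC)c(Oc2cc(OC)c(O)c(Oc3ccc(O)c(OC)c3F)c2)c(OC)c1 | intermediate
11 | ABC hydroxymethyl bisphenol, 2-[2-fluoro-4-hydroxy-5-(hydroxymethyl)-3-methoxyphenoxy]-6-methoxy-4-(2,4,6-trimethoxyphenoxy)phenol | COc1cc(OC)c(Oc2cc(OC)c(O)c(Oc3cc(CO)c(O)c(OC)c3F)c2)c(OC)c1 | intermediate
12 | ABC benzylic alcohol, {5-[2,3-dimethoxy-5-(2,4,6-trimethoxyphenoxy)phenoxy]-4-fluoro-2,3-dimethoxyphenyl}methanol | COc1cc(OC)c(Oc2cc(OC)c(OC)c(Oc3cc(CO)c(OC)c(OC)c3F)c2)c(OC)c1 | intermediate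
13 | ABC fluoroaldehyde, 5-[2,3-dimethoxy-5-(2,4,6-trimethoxyphenoxy)phenoxy]-4-fluoro-2,3-dimethoxybenzaldehyde | COc1cc(OC)c(Oc2cc(OC)c(OC)c(Oc3cc(C=O)c(OC)c(OC)c3F)c2)c(OC)c1 | intermediate
14 | 3,4-difluoroanisole | COc1ccc(F)c(F)c1 | starting material
15 | (2,3-difluoro-6-methoxyphenyl)trimethylsilane | COc1ccc(F)c(F)c1[Si](C)(C)C | intermediate
16 | 2,3-difluoro-5-methoxy-4-(trimethylsilyl)benzaldehyde | COc1cc(C=O)c(F)c(F)c1[Si](C)(C)C | intermediate
17 | 2,3-difluoro-5-methoxybenzaldehyde (rings E and G) | COc1cc(F)c(F)c(C=O)c1 | intermediate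
18 | 3,4,5-trimethoxyphenol (ring H) | COc1cc(O)cc(OC)c1OC | starting material
19 | GH aldehyde, 3-fluoro-5-methoxy-2-(3,4,5-trimethoxyphenoxy)benzaldehyde | COc1cc(F)c(Oc2cc(OC)c(OC)c(OC)c2)c(C=O)c1 | intermediate
20 | GH formate, 3-fluoro-5-methoxy-2-(3,4,5-trimethoxyphenoxy)phenyl formate | COc1cc(F)c(Oc2cc(OC)c(OC)c(OC)c2)c(OC=O)c1 | intermediate
21 | GH phenol, 3-fluoro-5-methoxy-2-(3,4,5-trimethoxyphenoxy)phenol | COc1cc(F)c(Oc2cc(OC)c(OC)c(OC)c2)c(O)c1 | intermediate
22 | GH salicylaldehyde, 4-fluoro-2-hydroxy-6-methoxy-3-(3,4,5-trimethoxyphenoxy)benzaldehyde | COc1cc(F)c(Oc2cc(OC)c(OC)c(OC)c2)c(O)c1C=O | intermediate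
23 | GH fluoroaldehyde, 4-fluoro-2,6-dimethoxy-3-(3,4,5-trimethoxyphenoxy)benzaldehyde | COc1cc(F)c(Oc2cc(OC)c(OC)c(OC)c2)c(OC)c1C=O | intermediate
24 | 2,6-dimethoxy-1,4-benzoquinone | COC1=CC(=O)C=C(OC)C1=O | starting material
25 | 2,6-dimethoxyhydroquinone, 2,6-dimethoxybenzene-1,4-diol (rings D and F) | COc1cc(O)cc(OC)c1O | intermediate
26 | EF phenol, 3-fluoro-2-(4-hydroxy-3,5-dimethoxyphenoxy)-5-methoxybenzaldehyde | COc1cc(F)c(Oc2cc(OC)c(O)c(OC)c2)c(C=O)c1 | intermediate
27 | EFGH dialdehyde, 3-fluoro-2-{4-[4-formyl-3,5-dimethoxy-2-(3,4,5-trimethoxyphenoxy)phenoxy]-3,5-dimethoxyphenoxy}-5-methoxybenzaldehyde | COc1cc(F)c(Oc2cc(OC)c(Oc3cc(OC)c(C=O)c(OC)c3Oc3cc(OC)c(OC)c(OC)c3)c(OC)c2)c(C=O)c1 | intermediate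
28 | EFGH bis-formate, the bis(formate ester) of 29 | COc1cc(F)c(Oc2cc(OC)c(Oc3cc(OC)c(OC=O)c(OC)c3Oc3cc(OC)c(OC)c(OC)c3)c(OC)c2)c(OC=O)c1 | intermediate
29 | EFGH bisphenol, 3-fluoro-2-{4-[4-hydroxy-3,5-dimethoxy-2-(3,4,5-trimethoxyphenoxy)phenoxy]-3,5-dimethoxyphenoxy}-5-methoxyphenol | COc1cc(F)c(Oc2cc(OC)c(Oc3cc(OC)c(O)c(OC)c3Oc3cc(OC)c(OC)c(OC)c3)c(OC)c2)c(O)c1 | intermediate
30 | EFGH salicylaldehyde, 4-fluoro-2-hydroxy-3-{4-[4-hydroxy-3,5-dimethoxy-2-(3,4,5-trimethoxyphenoxy)phenoxy]-3,5-dimethoxyphenoxy}-6-methoxybenzaldehyde | COc1cc(F)c(Oc2cc(OC)c(Oc3cc(OC)c(O)c(OC)c3Oc3cc(OC)c(OC)c(OC)c3)c(OC)c2)c(O)c1C=O | intermediate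
31 | EFGH fluoroaldehyde, 4-fluoro-2,6-dimethoxy-3-{3,5-dimethoxy-4-[3,4,5-trimethoxy-2-(3,4,5-trimethoxyphenoxy)phenoxy]phenoxy}benzaldehyde | COc1cc(F)c(Oc2cc(OC)c(Oc3cc(OC)c(OC)c(OC)c3Oc3cc(OC)c(OC)c(OC)c3)c(OC)c2)c(OC)c1C=O | intermediate
32 | ABCD phenol, 13 with the fluorine replaced by a 4-hydroxy-3,5-dimethoxyphenoxy group | COc1cc(OC)c(Oc2cc(OC)c(OC)c(Oc3cc(C=O)c(OC)c(OC)c3Oc3cc(OC)c(O)c(OC)c3)c2)c(OC)c1 | intermediate
33 | octamer dialdehyde, the nonadecamethyl ether of the target with formyl in place of the hydroxyl at position 3 of ring C and at position 4 of ring E | COc1cc(OC)c(Oc2cc(OC)c(OC)c(Oc3cc(C=O)c(OC)c(OC)c3Oc3cc(OC)c(Oc4cc(OC)c(C=O)c(OC)c4Oc4cc(OC)c(Oc5cc(OC)c(OC)c(OC)c5Oc5cc(OC)c(OC)c(OC)c5)c(OC)c4)c(OC)c3)c2)c(OC)c1 | intermediate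
34 | octamer bis-formate, the bis(formate ester) of 35 | COc1cc(OC)c(Oc2cc(OC)c(OC)c(Oc3cc(OC=O)c(OC)c(OC)c3Oc3cc(OC)c(Oc4cc(OC)c(OC=O)c(OC)c4Oc4cc(OC)c(Oc5cc(OC)c(OC)c(OC)c5Oc5cc(OC)c(OC)c(OC)c5)c(OC)c4)c(OC)c3)c2)c(OC)c1 | intermediate
35 | octamer diol, the nonadecamethyl ether of the target with free hydroxyl at position 3 of ring C and position 4 of ring E | COc1cc(OC)c(Oc2cc(OC)c(OC)c(Oc3cc(O)c(OC)c(OC)c3Oc3cc(OC)c(Oc4cc(OC)c(O)c(OC)c4Oc4cc(OC)c(Oc5cc(OC)c(OC)c(OC)c5Oc5cc(OC)c(OC)c(OC)c5)c(OC)c4)c(OC)c3)c2)c(OC)c1 | intermediate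
36 | CNP0175816.0, the free octameric polyphenol with twenty-one hydroxyls | Oc1cc(O)c(Oc2cc(O)c(O)c(Oc3cc(O)c(O)c(O)c3Oc3cc(O)c(Oc4cc(O)c(O)c(O)c4Oc4cc(O)c(Oc5cc(O)c(O)c(O)c5Oc5cc(O)c(O)c(O)c5)c(O)c4)c(O)c3)c2)c(O)c1 | target

**Totals**
Total step count: 24.
Longest linear sequence: 14 steps (14 → 15 → 16 → 17 → 19 → 21 → 22 → 23 → 27 → 29 → 30 → 31 → 33 → 35 → 36).

**Steps most likely to fail**

Step 22.
- Risk: addition to the doubly flanked fluoride of ring C may be slow. The flanked oxygen, a second molecule of 13 or traces of air could then compete. Site selectivity would erode, the hydroquinone would be oxidised, or aryloxy groups para to formyl would be exchanged at the higher temperature.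
- Fallback: it sets out from 13 and comes back at 32, and so at 33. The choice between the two oxygens is handed to a protecting group, and the two couplings are run as separate, purified operations.
- Commercial syringaldehyde is treated with MOMCl and iPr2NEt to give 3,5-dimethoxy-4-(methoxymethoxy)benzaldehyde F1.
- Baeyer–Villiger oxidation with mCPBA gives 3,5-dimethoxy-4-(methoxymethoxy)phenyl formate F2. Methanolysis gives 3,5-dimethoxy-4-(methoxymethoxy)phenol F3, in which only the open oxygen is free.
- An excess of this phenol displaces the fluoride of 13 (Cs2CO3, DMSO) to give the methoxymethyl ether of the ABCD phenol F4.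
- Dilute HCl in THF–iPrOH releases 32. It is isolated and then joined to 31 under the second-stage conditions to give 33.

Step 24.
- Risk: nineteen cleavages must all go to completion while boron chelates of the growing catechol and pyrogallol units fall out of solution. The free polyphenol may also be oxidised by air during chromatography.
- Fallback: it sets out from 35 and comes back at 36. Purification is moved to a protected derivative.
- After the BBr3 treatment and quench, the crude polyphenol is acetylated at once (Ac2O, pyridine) to the henicosaacetate of the target F5.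
- This derivative tolerates air and silica gel, so it can be separated from partly methylated material.
- Methanolysis with HCl in MeOH (from AcCl) under Ar then gives 36 with only volatile side products.

Step 20 (the same concern applies to step 14).
- Risk: neighbouring ether oxygens may hold the magnesium, or the crowded carbon between hydroxyl and methoxy may react too slowly. O-methoxymethylation of the phenols would then overtake C-formylation.
- Fallback: it sets out from 29 and comes back at 31. The magnesium template is replaced by a covalent boron template, with the oxidation level adjusted afterwards as in steps 7 and 8.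
- PhB(OH)2, (CH2O)n and cat. EtCO2H in refluxing toluene with removal of water give the ring E 2-phenyl-4H-1,3,2-benzodioxaborin F6.
- Exchange with propane-1,3-diol frees the EFGH salicyl alcohol F7.
- MeI and K2CO3 give the EFGH benzylic alcohol F8, and MnO2 oxidises it to 31.

**Further compounds**
F1 | step 22 | 3,5-dimethoxy-4-(methoxymethoxy)benzaldehyde | COCOc1c(OC)cc(C=O)cc1OC
F2 | step 22 | 3,5-dimethoxy-4-(methoxymethoxy)phenyl formate | COCOc1c(OC)cc(OC=O)cc1OC
F3 | step 22 | 3,5-dimethoxy-4-(methoxymethoxy)phenol | COCOc1c(OC)cc(O)cc1OC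
F4 | step 22 | methoxymethyl ether of the ABCD phenol | COc1cc(OC)c(Oc2cc(OC)c(OC)c(Oc3cc(C=O)c(OC)c(OC)c3Oc3cc(OC)c(OCOC)c(OC)c3)c2)c(OC)c1
F5 | step 24 | henicosaacetate of the target | CC(=O)Oc1cc(OC(C)=O)c(Oc2cc(OC(C)=O)c(OC(C)=O)c(Oc3cc(OC(C)=O)c(OC(C)=O)c(OC(C)=O)c3Oc3cc(OC(C)=O)c(Oc4cc(OC(C)=O)c(OC(C)=O)c(OC(C)=O)c4Oc4cc(OC(C)=O)c(Oc5cc(OC(C)=O)c(OC(C)=O)c(OC(C)=O)c5Oc5cc(OC(C)=O)c(OC(C)=O)c(OC(C)=O)c5)c(OC(C)=O)c4)c(OC(C)=O)c3)c2)c(OC(C)=O)c1
F6 | step 20 | ring E 2-phenyl-4H-1,3,2-benzodioxaborin of the EFGH series | COc1cc(F)c(Oc3cc(OC)c(Oc4cc(OC)c(O)c(OC)c4Oc4cc(OC)c(OC)c(OC)c4)c(OC)c3)c2OB(c3ccccc3)OCc12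
F7 | step 20 | EFGH salicyl alcohol | COc1cc(F)c(Oc2cc(OC)c(Oc3cc(OC)c(O)c(OC)c3Oc3cc(OC)c(OC)c(OC)c3)c(OC)c2)c(O)c1CO
F8 | step 20 | EFGH benzylic alcohol | COc1cc(F)c(Oc2cc(OC)c(Oc3cc(OC)c(OC)c(OC)c3Oc3cc(OC)c(OC)c(OC)c3)c(OC)c2)c(OC)c1CO
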